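Count the capture agent first. It is the reagent charged in the smallest amount, and each capture agent takes up one open intermediate, so in this flask at most 30.0% of the substrate can end as trapped intermediate. Call that figure, capture agent charged over substrate charged, the capture share s.

common to all: capture agent 0.234 M

| flask | substrate | partner | remark | time |
|---|---|---|---|---|
| maple | 1.1 M | 1.4 M | run made earlier |  |
| cedar | 1.7 M | 1.4 M | run made earlier |  |
| flask | 0.78 M | 1.40 M |  | 1.0 h |

- maple (time / min: isomer of the product / %, target / %): 4.00: 39.6, 5.9; 12.0: 39.4, 5.8; 20.0: 39.5, 6.4; 30.0: 39.3, 5.6; 50.0: 39.4, 6.1
- cedar (time / min: isomer of the product / %, target / %): 10.0: 33.0, 5.3; 20.0: 33.1, 4.9; 30.0: 33.3, 4.7; 40.0: 32.7, 5.1; 50.0: 33.0, 4.8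

(readings scatter by 0.3 percentage points)

* ratio of isomer of the product to target at 6.0 s
* ratio of isomer of the product to target at 2.5 min
* ratio of isomer of the product to target at 1.0 h

- steps that have been proposed: open intermediate + capture agent -> trapped intermediate; partner -> decomposed reagent; substrate + partner -> open intermediate + released group; open intermediate <-> isomer of the product; open intermediate <-> target

Turn the question round: what would keep the ratio of isomer to target moving at the hour? One way is capture agent still present and drawing on open intermediate, and some is sure to be left over where s stands above the share of substrate that turns over. In the maple run s was 21.3%, while isomer and target together read 45.5% at the first reading, more than s. In the cedar run s was 13.8% against 38.3%. Both runs then read flat up to 50.0 min.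

The share read was higher in maple, with less substrate against the same partner. Your flask has less substrate still, so I expect it to turn over at least the maple share, 16 percentage points above its s. I therefore commit, for the hour, to the ratio of isomer to target read on the maple plateau, 6.62. Before 4.00 min there are no readings, and I give no number.

The forecast gives 6.6 at 6.0 s, 6.6 at 2.5 min and 6.6 at 1.0 h, with the warning that “if the steps are reversible, the early kinetic ratio could differ, most likely lower”.

The flask gives 0.340 at 6.0 s, 5.58 at 2.5 min and 6.83 at 1.0 h.

    open intermediate + capture agent → trapped intermediate (k = 0.0440 L mol⁻¹ s⁻¹)
    partner → decomposed reagent (k = 0.00670 s⁻¹)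
    substrate + partner → open intermediate + released group (k = 0.0210 L mol⁻¹ s⁻¹)
    open intermediate ⇌ isomer of the product (K = 2.80, k = 0.0230 s⁻¹)
    open intermediate ⇌ target (K = 0.410, k = 0.110 s⁻¹)

In the flask, the half-life of the isomer for going back through open intermediate is 1.4 min, short against the 1.0 h of the run, which is the mark of thermodynamic control at the hour. There the flask holds trapped intermediate at 30.0%, matching its s of 30.0%, with capture agent at 0% of its charge. The neighbour charged with 0.20 M of substrate has s of 117%, above the 97.7% of its substrate that turned over; at the hour it keeps 20.9% of its capture agent and stands at a ratio of 7.25.

Readings and results were computed on assumed constants; noise was put on by code.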